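The runs come from a simulation for substances that don't exist; scatter was added.

Slowness marks the right-handed substrate: in the oak run at 6.00 min it still reads 48.8%, and the left-handed substrate reads less, 22.9%.

| flask | left-handed substrate | right-handed substrate | reagent | free catalyst | remark | time |
|---|---|---|---|---|---|---|
| cedar | 20 mM | 20 mM | 15 mM | 40 µM | run made earlier |  |
| oak | 20 mM | 20 mM | 22 mM | 40 µM | run made earlier |  |
| flask | 20 mM | 20 mM | 30.0 mM | 40 µM |  | 6.0 min |

- cedar (time / min: left-handed substrate / %, right-handed substrate / %): 0.500: 45.2, 48.4; 0.667: 43.3, 49.3; 1.00: 40.4, 48.6; 1.50: 40.3, 46.5; 2.50: 33.3, 48.0; 4.00: 32.6, 46.6; 6.00: 30.1, 48.1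
- oak (time / min: left-handed substrate / %, right-handed substrate / %): 0.500: 41.5, 49.6; 0.667: 41.8, 50.3; 1.00: 36.2, 49.7; 1.50: 33.2, 46.8; 2.50: 27.4, 49.5; 4.00: 25.7, 47.7; 6.00: 22.9, 48.8

(scatter of a reading: 1 percentage point)

1. part of the left-handed substrate and right-handed substrate charged together that has reacted at 6.0 min
2. excess of left-handed product over right-handed product in the product at 6.0 min
3. excess of right-handed substrate over left-handed substrate among what is left of the two at 6.0 min

- free catalyst is single-handed; left-handed substrate and right-handed substrate are mirror images of each other, charged as a racemate, each of them at the stated concentration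
- the analysis behind the earlier runs scatters by 1 percentage point, standard deviation
- steps thought possible: 2 free catalyst -> spent catalyst; free catalyst + left-handed substrate <-> catalyst intermediate A; left-handed product <-> right-handed product; reagent <-> dormant form; free catalyst + right-handed substrate <-> catalyst intermediate B; reagent + catalyst intermediate B -> free catalyst + right-handed product; reagent + catalyst intermediate A -> free catalyst + left-handed product
- an excess is the difference of the two amounts in percent of their sum
- an excess is below zero if the other one leads

I hand you this flask with one number, the selectivity factor: the logarithm of the fraction of left-handed substrate remaining over the same logarithm for the right-handed substrate. Pooling the readings of both runs from 2.50 min on, I read 14.6, a rough reading: the oak run's right-handed substrate stands 1.2 percentage points below its start at 6.00 min, and a reading scatters by 1 point.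

I scale the oak run's logarithmic loss by the reagent charges, which gives 1.06 for this flask. So at 6.0 min I expect about 17.2% left-handed and 46.5% right-handed substrate. That means 36.3% reacted and a substrate excess of 46.0%. The product excess reckoned from these two losses is 80.7%, but that is the excess as made, and neither run read the product, so no reading stands behind it.

The forecast says, in the order asked, 36%, 81% and 46%, and warns: “Possible saturation or product racemisation is untested”.

The flask gives, in the same order, 40.6%, 1.04% and 52.3%.

    2 free catalyst → spent catalyst (k = 178 M⁻¹ s⁻¹)
    free catalyst + left-handed substrate ⇌ catalyst intermediate A (K = 70.0 M⁻¹, k = 10800 M⁻¹ s⁻¹)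
    left-handed product ⇌ right-handed product (k = 0.0207 s⁻¹)
    reagent ⇌ dormant form (K = 0.778, k = 0.00218 s⁻¹)
    free catalyst + right-handed substrate ⇌ catalyst intermediate B (K = 16.5 M⁻¹, k = 14100 M⁻¹ s⁻¹)
    reagent + catalyst intermediate B → free catalyst + right-handed product (k = 87.7 M⁻¹ s⁻¹)
    reagent + catalyst intermediate A → free catalyst + left-handed product (k = 270 M⁻¹ s⁻¹)

In this flask, the unbound left-handed rest of 28% and the selectivity factor give a right-handed rest of 91.8%, against 91% found, and an excess as made of 79.6%. The product shows 1.04%, and the half-life of left-handed product turning into right-handed product, by that forward step alone at 6.00 min, is 0.56 min, short against the 6.0 min of the run.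

In the neighbour flask with 51 mM of reagent, the left-handed rest of 8.4% and the factor give a right-handed rest of 84.5% and an excess as made of 71.1%. That flask computes to a right-handed rest of 82% and a product excess of 0.201%.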